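**Retrosynthetic overview**
1. The last operation cuts the sp–sp2 bond of the E-enyne (alkenyl iodide plus terminal alkyne, Sonogashira). In the same flask it also cuts the C6–O1, C6–OMe and ester O–Me bonds. The target falls to (E)-1-iodoundeca-1,10-diene, methanol and an acyclic keto acid with one stereocentre.
2. Enabling feature: in the 1,2-dioxane ring (O1, O2, C3, C4, C5, C6), C6 is a peroxyketal carbon at the ketone level, 1,4 to C3. The (3S,6R) isomer is the thermodynamic chair (C6–OMe axial and anomeric to O1, both carbon arms equatorial), so C6 can be formed reversibly under control of C3. The alkyne C–H lies three CH2 groups from the ring, and the finished O1–O2 bond carries no O–H.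
3. C3–O2 is set earlier by iminium-catalysed enantioselective β-peroxidation of (E)-6-oxoundec-2-en-10-ynal with 2-methoxypropan-2-yl hydroperoxide, followed by Pinnick oxidation.
4. The enal comes from hex-5-ynoic acid (Weinreb ketone synthesis, alkene-selective ozonolysis, formyl Wittig). The iodide comes from 9-bromonon-1-ene (acetylide alkylation, alkyne-selective hydrozirconation–iodination).
5. Ring order: the only ring, the 1,2-dioxane, is closed in the first stage of the last step, directly before the C–C coupling.

Key step: step 10

Assumption: the sense of induction in step 6 is taken from the usual steric-shielding model of diarylprolinol silyl ether iminium ions (attack anti to the CPh2OSiMe3 group of the s-trans E-iminium ion), which assigns the (R)-catalyst to the (3S)-peroxide.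

Step 1
Reactants: 1 hex-5-ynoic acid
Product: 3 N-methoxy-N-methylhex-5-ynamide, via acyl imidazolide 2 (not isolated)
Conditions: CDI, CH2Cl2, rt; then MeNH(OMe)·HCl, rt
Reagents that add atoms: N,O-dimethylhydroxylamine hydrochloride, CNOC.Cl; 1,1'-carbonyldiimidazole, O=C(n1ccnc1)n1ccnc1 (imidazolyl group of 2 only)
Why: Weinreb amide formation through acyl imidazolide activation is a standard amidation that leaves the terminal alkyne untouched and creates no stereocentre.

Step 2
Reactants: 3 N-methoxy-N-methylhex-5-ynamide; 4 but-3-enylmagnesium bromide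
Product: 5 dec-1-en-9-yn-5-one
Conditions: 4 (2.3 equiv), THF, −20 to 0 °C
Reagents that add atoms: none
Why: Weinreb ketone synthesis: the chelated tetrahedral magnesium adduct survives until quench and so stops at the ketone, while the extra equivalent of 4 only deprotonates the alkyne C–H, which is restored on work-up.

Step 3
Reactants: 5 dec-1-en-9-yn-5-one
Product: 7 4-oxonon-8-ynal, via secondary ozonide 6 (not isolated)
Conditions: O3/O2, CH2Cl2, −78 °C (Sudan Red 7B end-point); then Me2S, −78 °C to rt
Reagents that add atoms: ozone, [O-][O+]=O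
Why: Chemoselective ozonolysis with reductive work-up: the monosubstituted alkene undergoes the 1,3-dipolar cycloaddition with ozone far faster than the alkyne, so that dosing to an indicator end-point should spare the triple bond.

Step 4
Reactants: 7 4-oxonon-8-ynal; 8 (triphenylphosphoranylidene)acetaldehyde
Product: 9 (2E)-6-oxoundec-2-en-10-ynal
Conditions: 8 (1.05 equiv), toluene, rt to 40 °C
Reagents that add atoms: none
Why: Wittig olefination with a stabilised formyl ylide attacks only the aldehyde, not the ketone, and should give the E-enal because oxaphosphetane formation from stabilised ylides favours the trans adduct.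

Step 5
Reactants: 10 2,3-dimethylbut-2-ene
Product: 12 2-methoxypropan-2-yl hydroperoxide, via acetone O-oxide 11 (not isolated)
Conditions: O3/O2, MeOH/CH2Cl2, −78 °C; kept and used as a titrated solution
Reagents that add atoms: ozone, [O-][O+]=O; methanol, CO
Why: Ozonolysis in a participating solvent: Criegee cleavage of the symmetrical alkene gives acetone and carbonyl oxide 11, which methanol traps as the hydroperoxy ketal.

Step 6
Reactants: 9 (2E)-6-oxoundec-2-en-10-ynal; 12 2-methoxypropan-2-yl hydroperoxide
Product: 13 (3S)-3-[(2-methoxypropan-2-yl)peroxy]-6-oxoundec-10-ynal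
Conditions: (R)-diphenylprolinol trimethylsilyl ether (10 mol%), PhCO2H (10 mol%), 12 (1.5 equiv), toluene, 0 °C
Reagents that add atoms: none
Why: Iminium-catalysed enantioselective oxa-Michael addition (β-peroxidation) of an alkyl hydroperoxide to an enal: the bulky amine condenses only with the aldehyde, its CPh2OSiMe3 group shields one face of the s-trans E-iminium ion so that the peroxide oxygen reaches C3 from the open face and sets 3S, and the acid co-catalyst protonates the enamine before it can close to an epoxide.

Step 7
Reactants: 13 (3S)-3-[(2-methoxypropan-2-yl)peroxy]-6-oxoundec-10-ynal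
Product: 14 (3S)-3-[(2-methoxypropan-2-yl)peroxy]-6-oxoundec-10-ynoic acid
Conditions: NaClO2, NaH2PO4, 2-methylbut-2-ene, t-BuOH/H2O, 0 °C
Reagents that add atoms: sodium chlorite, [Na+].[O-]Cl=O
Why: Pinnick oxidation runs in a weakly acidic buffer that should neither enolise C2 (no β-elimination of the peroxide, C3 untouched) nor hydrolyse the perketal, while 2-methylbut-2-ene removes hypochlorous acid before it can reach the alkyne.

Step 8
Reactants: 15 9-bromonon-1-ene; 16 lithium acetylide–ethylenediamine complex
Product: 17 undec-1-en-10-yne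
Conditions: DMSO, 10 °C to rt
Reagents that add atoms: none
Why: SN2 alkylation of an acetylide by a primary bromide in a dipolar aprotic solvent is standard and leaves the remote alkene in place.

Step 9
Reactants: 17 undec-1-en-10-yne
Product: 19 (E)-1-iodoundeca-1,10-diene, via alkenylzirconocene 18 (not isolated)
Conditions: Cp2Zr(H)Cl (1.05 equiv), CH2Cl2, rt, dark; then I2 (1.0 equiv), 0 °C
Reagents that add atoms: iodine, [I][I]; Cp2Zr(H)Cl, [H][Zr](Cl)(C1C=CC=C1)C1C=CC=C1 (zirconocene fragment of 18 only)
Why: Hydrozirconation–iodinolysis: Cp2Zr(H)Cl adds syn and anti-Markovnikov to the terminal alkyne, which reacts much faster than the monosubstituted alkene when one equivalent is used, and iodine cleaves the C–Zr bond with retention to fix the E geometry.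

Step 10
Reactants: 14 (3S)-3-[(2-methoxypropan-2-yl)peroxy]-6-oxoundec-10-ynoic acid; 19 (E)-1-iodoundeca-1,10-diene
Product: 24 target, via hydroperoxy keto acid 20 (not isolated), via peroxyhemiketal acid 21 (not isolated), via methoxydioxane acid 22 (not isolated), via dioxane alkyne ester 23 (not isolated)
Conditions: CSA (0.2 equiv), MeOH, rt, until no O–H peroxide and no free acid remain; then Et3N (6 equiv), THF, argon sparge, 19 (1.1 equiv), PdCl2(PPh3)2 (3 mol%), CuI (6 mol%), rt
Reagents that add atoms: methanol, CO (two equivalents: C6–OMe and ester OMe)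
Why: In methanol containing camphorsulfonic acid the acetone perketal of 14 is methanolysed to hydroperoxide 20, whose terminal oxygen adds to the C6 ketone in a 6-exo-trig closure to give the 1,2-dioxane as hemiketal 21; ionisation to the ring peroxycarbenium ion and capture of methanol gives peroxyketal 22, and Fischer esterification of the unhindered acid gives 23. All C6–O bond formations are reversible, so both C6 epimers drain into the chair with the C3 CH2CO2Me arm and the C6 pentynyl arm equatorial and the C6 methoxy group axial (anomeric interaction with ring O1), which means that the one stereocentre C3 dictates 6R. Once no O–H peroxide is left the acid is quenched with Et3N and a Sonogashira coupling is run in the same flask: zerovalent palladium inserts into the C–I bond of 19, the copper acetylide of 23 transmetalates, and reductive elimination forms the sp–sp2 bond with retention of the E geometry. The closest known reaction types are the acid-catalysed conversion of 1,2-dioxan-3-ols into 3-methoxy-1,2-dioxanes and the palladium/copper-catalysed alkynylation of alkenyl iodides in the presence of dialkyl peroxides. The step needs C–I insertion to outrun O–O cleavage and to ignore the terminal alkene, which is secured by the very fast oxidative addition of an alkenyl iodide at room temperature, by the fully alkylated and flanked O1–O2 bond of 23 and by the three CH2 groups that hold the alkyne away from the ring. Four components (14, two molecules of methanol, 19) thereby deliver the ring, the second stereocentre, both methoxy groups and the full C22 chain.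

**Compound list**
1 | hex-5-ynoic acid | C#CCCCC(=O)O | starting material
2 | 1-(hex-5-ynoyl)-1H-imidazole | C#CCCCC(=O)n1ccnc1 | intermediate
3 | N-methoxy-N-methylhex-5-ynamide | C#CCCCC(=O)N(C)OC | intermediate
4 | but-3-enylmagnesium bromide | C=CCC[Mg]Br | starting material
5 | dec-1-en-9-yn-5-one | C=CCCC(=O)CCCC#C | intermediate
6 | 1-(1,2,4-trioxolan-3-yl)oct-7-yn-3-one (secondary ozonide) | C#CCCCC(=O)CCC1OCOO1 | intermediate
7 | 4-oxonon-8-ynal | O=CCCC(=O)CCCC#C | intermediate
8 | (triphenylphosphoranylidene)acetaldehyde | O=CC=P(c1ccccc1)(c1ccccc1)c1ccccc1 | starting material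
9 | (2E)-6-oxoundec-2-en-10-ynal | C#CCCCC(=O)CC/C=C/C=O | intermediate
10 | 2,3-dimethylbut-2-ene | CC(C)=C(C)C | starting material
11 | acetone O-oxide (carbonyl oxide) | CC(C)=[O+][O-] | intermediate
12 | 2-methoxypropan-2-yl hydroperoxide | COC(C)(C)OO | intermediate
13 | (3S)-3-[(2-methoxypropan-2-yl)peroxy]-6-oxoundec-10-ynal | C#CCCCC(=O)CC[C@@H](CC=O)OOC(C)(C)OC | intermediate
14 | (3S)-3-[(2-methoxypropan-2-yl)peroxy]-6-oxoundec-10-ynoic acid | C#CCCCC(=O)CC[C@@H](CC(=O)O)OOC(C)(C)OC | intermediate
15 | 9-bromonon-1-ene | C=CCCCCCCCBr | starting material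
16 | lithium acetylide–ethylenediamine complex | [Li+].[C-]#C.NCCN | starting material
17 | undec-1-en-10-yne | C=CCCCCCCCC#C | intermediate
18 | chlorobis(cyclopentadienyl)[(1E)-undeca-1,10-dien-1-yl]zirconium | C=CCCCCCCC/C=C/[Zr](Cl)(C1C=CC=C1)C1C=CC=C1 | intermediate
19 | (E)-1-iodoundeca-1,10-diene | C=CCCCCCCC/C=C/I | intermediate
20 | (3S)-3-hydroperoxy-6-oxoundec-10-ynoic acid | C#CCCCC(=O)CC[C@@H](CC(=O)O)OO | intermediate
21 | 2-[(3S)-6-hydroxy-6-(pent-4-yn-1-yl)-1,2-dioxan-3-yl]acetic acid (both C6 epimers, interconverting) | C#CCCCC1(O)CC[C@@H](CC(=O)O)OO1 | intermediate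
22 | 2-[(3S,6R)-6-methoxy-6-(pent-4-yn-1-yl)-1,2-dioxan-3-yl]acetic acid | C#CCCC[C@]1(OC)CC[C@@H](CC(=O)O)OO1 | intermediate
23 | methyl 2-[(3S,6R)-6-methoxy-6-(pent-4-yn-1-yl)-1,2-dioxan-3-yl]acetate | C#CCCC[C@]1(OC)CC[C@@H](CC(=O)OC)OO1 | intermediate
24 | methyl 2-[(3S,6R)-6-[(6E)-hexadeca-6,15-dien-4-yn-1-yl]-6-methoxy-1,2-dioxan-3-yl]acetate | C=CCCCCCCC/C=C/C#CCCC[C@]1(OC)CC[C@@H](CC(=O)OC)OO1 | target

**Total step count:** 10. **Longest linear sequence:** 7 (steps 1, 2, 3, 4, 6, 7, 10).

**Steps most likely to fail**

Step 6.
- What may go wrong: the β-peroxy enamine may collapse by intramolecular displacement at the O–O bond (epoxidation). Facial selectivity may be poor, or reversible addition may erode the enantiomeric purity.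
- Fallback: the peroxide is delivered intramolecularly and the enantiomers are then separated. It sets out from 7 and comes back at 23.
- Wittig olefination of 7 with methyl (triphenylphosphoranylidene)acetate gives methyl (2E)-6-oxoundec-2-en-10-ynoate F1.
- Urea–hydrogen peroxide with catalytic TsOH in MeOH converts the ketone into racemic methyl (2E)-6-hydroperoxy-6-methoxyundec-2-en-10-ynoate F2.
- Et2NH in CF3CH2OH triggers the 6-exo-trig oxa-Michael closure. CSA/MeOH then equilibrates C6 to racemic methyl 2-[(3S*,6R*)-6-methoxy-6-(pent-4-yn-1-yl)-1,2-dioxan-3-yl]acetate F3.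
- Preparative chromatography on a chiral stationary phase gives 23 and sets aside the (3R,6S)-enantiomer F4.
- Compound 23 then enters the second stage of step 10.

Step 10.
- What may go wrong: ring closure or esterification may be incomplete when the metals are added, so that residual O–H peroxide is reduced by phosphine and monovalent copper. The O1–O2 bond may itself be cleaved by low-valent metal. The alkyne may homocouple oxidatively.
- Fallback: the order of events is inverted so that no peroxide ever meets a transition metal. It sets out from 9 and 19 and comes back at 24.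
- The Sonogashira coupling (PdCl2(PPh3)2, CuI, Et3N, THF, rt) is run on the peroxide-free enal to give (2E,12E)-6-oxodocosa-2,12,21-trien-10-ynal F5.
- β-Peroxidation with 12 under the conditions of step 6 gives (3S,12E)-3-[(2-methoxypropan-2-yl)peroxy]-6-oxodocosa-12,21-dien-10-ynal F6.
- Pinnick oxidation gives (3S,12E)-3-[(2-methoxypropan-2-yl)peroxy]-6-oxodocosa-12,21-dien-10-ynoic acid F7.
- Metal-free CSA/MeOH then carries F7 through chain-extended hydroperoxy keto acid F8, chain-extended peroxyhemiketal acid F9 and chain-extended methoxydioxane acid F10 to 24.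

Step 9.
- What may go wrong: discrimination between the alkyne and the terminal alkene in the hydrozirconation may be incomplete, with loss of the alkene by over-addition and iodination.
- Fallback: the iodoalkene is built from an aldehyde, so that no alkyne competes with the alkene. It sets out from 15 and comes back at 19.
- Mg in THF converts 15 into non-8-enylmagnesium bromide F11.
- Formylation with DMF gives dec-9-enal F12.
- Takai olefination (CHI3, CrCl2, THF, 0 °C) should give 19 mainly as the E isomer, with any Z isomer removed by chromatography.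

**Further compounds**
F1 | step 6 | methyl (2E)-6-oxoundec-2-en-10-ynoate | C#CCCCC(=O)CC/C=C/C(=O)OC
F2 | step 6 | methyl (2E)-6-hydroperoxy-6-methoxyundec-2-en-10-ynoate (racemic) | C#CCCCC(OC)(OO)CC/C=C/C(=O)OC
F3 | step 6 | methyl 2-[(3S*,6R*)-6-methoxy-6-(pent-4-yn-1-yl)-1,2-dioxan-3-yl]acetate (racemic) | C#CCCCC1(OC)CCC(CC(=O)OC)OO1
F4 | step 6 | methyl 2-[(3R,6S)-6-methoxy-6-(pent-4-yn-1-yl)-1,2-dioxan-3-yl]acetate | C#CCCC[C@@]1(OC)CC[C@H](CC(=O)OC)OO1
F5 | step 10 | (2E,12E)-6-oxodocosa-2,12,21-trien-10-ynal | C=CCCCCCCC/C=C/C#CCCCC(=O)CC/C=C/C=O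
F6 | step 10 | (3S,12E)-3-[(2-methoxypropan-2-yl)peroxy]-6-oxodocosa-12,21-dien-10-ynal | C=CCCCCCCC/C=C/C#CCCCC(=O)CC[C@@H](CC=O)OOC(C)(C)OC
F7 | step 10 | (3S,12E)-3-[(2-methoxypropan-2-yl)peroxy]-6-oxodocosa-12,21-dien-10-ynoic acid | C=CCCCCCCC/C=C/C#CCCCC(=O)CC[C@@H](CC(=O)O)OOC(C)(C)OC
F8 | step 10 | (3S,12E)-3-hydroperoxy-6-oxodocosa-12,21-dien-10-ynoic acid | C=CCCCCCCC/C=C/C#CCCCC(=O)CC[C@@H](CC(=O)O)OO
F9 | step 10 | 2-[(3S)-6-[(6E)-hexadeca-6,15-dien-4-yn-1-yl]-6-hydroxy-1,2-dioxan-3-yl]acetic acid (both C6 epimers) | C=CCCCCCCC/C=C/C#CCCCC1(O)CC[C@@H](CC(=O)O)OO1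
F10 | step 10 | 2-[(3S,6R)-6-[(6E)-hexadeca-6,15-dien-4-yn-1-yl]-6-methoxy-1,2-dioxan-3-yl]acetic acid | C=CCCCCCCC/C=C/C#CCCC[C@]1(OC)CC[C@@H](CC(=O)O)OO1
F11 | step 9 | non-8-enylmagnesium bromide | C=CCCCCCCC[Mg]Br
F12 | step 9 | dec-9-enal | C=CCCCCCCCC=O
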